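**Plan**

- Labels: the upper eriodictyol unit is rings A, B, C (C2, C3, C4); the lower naringenin unit is rings D, E, F (C2''–C8a''); the units meet at C3–C8''.
- Retrosynthesis: cut O1–C2 (oxa-Michael) and C2=C3 (condensation with the ring B aldehyde), then C4–C4a (Friedel–Crafts acylation), which leaves a CH2CO2R arm on C8''. Then cut C8''–C8a'' and C4a''–C5'' of ring D (Diels–Alder/aromatisation), and last C2''–C3'' and O1''–C8a'' of ring F (hetero-Diels–Alder).
- Enabling feature: ring D is a pentasubstituted phloroglucinol ring. Its C5''/C7'' oxygens and C8'' carbon branch map onto a 1,1,3-trioxygenated diene, and C4a''–C8a'', flanked by C4''=O and O1'', maps onto the enone of a dihydropyranone. Building the ring this way puts the branch at C8'' beside O1'' and leaves C6'' free.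
- Forward order: ring F (carrying ring E), then ring D, then ring A attached, then ring C closed (bringing ring B), then global debenzylation.
- Stereochemistry: C2'' (R) from a BINOL–Ti(OiPr)4 hetero-Diels–Alder reaction; C2 (R) from a cinchona-thiourea-catalysed oxa-Michael closure; C3 (S) by thermodynamic trans protonation.

Key step: step 7

Assumption: compounds 1, 2, 8, 9, 21 and 24 are taken as purchasable, and the sense of induction in step 1 is assigned by analogy with simple aryl aldehydes; should it prove opposite, the enantiomeric ligand is used with no other change. In step 13, whichever of the two pseudoenantiomeric alkaloid catalysts gives 27 is meant.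

**Route**

Step 1
Reactants: 1 4-(benzyloxy)benzaldehyde; 2 (E)-1-methoxy-3-(trimethylsilyloxy)buta-1,3-diene
Product: 4 (2R)-2-[4-(benzyloxy)phenyl]-2,3-dihydro-4H-pyran-4-one, via aldol silyl ether 3 (not isolated)
Conditions: (R)-BINOL (20 mol%), Ti(OiPr)4 (10 mol%), 4 Å molecular sieves, Et2O, −20 °C; then CF3CO2H, CH2Cl2, 0 °C
Reagents that add atoms: none
Why: Catalytic asymmetric hetero-Diels–Alder reaction run as a Mukaiyama aldol addition followed by acid-induced cyclisation with loss of methanol; the BINOL–titanium Lewis acid exposes one face of the aldehyde and so sets C2'' as (R).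

Step 2
Reactants: 4 (2R)-2-[4-(benzyloxy)phenyl]-2,3-dihydro-4H-pyran-4-one
Product: 6 (2R)-2-[4-(benzyloxy)phenyl]-5-(phenylsulfanyl)-2,3-dihydro-4H-pyran-4-one, via chlorosulfide adduct 5 (not isolated)
Conditions: PhSH, N-chlorosuccinimide, CH2Cl2, 0 °C; then 4, −78 → 0 °C; then Et3N, 0 °C
Reagents that add atoms: benzenesulfenyl chloride, ClSc1ccccc1 (formed in the flask from thiophenol, Sc1ccccc1, and N-chlorosuccinimide)
Why: Electrophilic α-sulfenylation of a vinylogous ester by addition–elimination: the sulfenyl chloride attacks the nucleophilic enol ether carbon C5, chloride is captured at C6, and triethylamine removes HCl to restore the enone without touching C2.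

Step 3
Reactants: 6 (2R)-2-[4-(benzyloxy)phenyl]-5-(phenylsulfanyl)-2,3-dihydro-4H-pyran-4-one
Product: 7 (2R)-2-[4-(benzyloxy)phenyl]-5-(phenylsulfinyl)-2,3-dihydro-4H-pyran-4-one (both sulfur epimers)
Conditions: mCPBA (1.0 equiv), CH2Cl2, −78 → −30 °C
Reagents that add atoms: mCPBA, O=C(OO)c1cccc(Cl)c1
Why: Sulfide-to-sulfoxide oxidation with one equivalent of peracid at low temperature, where the electron-poor enone double bond and the benzyl ether are inert; the configuration at sulfur does not matter because the group is lost in step 7.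

Step 4
Reactants: 8 4-tert-butoxy-4-oxobutanoic acid (mono-tert-butyl succinate); 9 potassium 3-methoxy-3-oxopropanoate (potassium monomethyl malonate)
Product: 12 6-tert-butyl 1-methyl 3-oxohexanedioate, via acyl imidazolide 10 (not isolated), via acylmalonic half ester 11 (not isolated)
Conditions: 1,1'-carbonyldiimidazole, THF, rt; then 9, MgCl2, Et3N, MeCN, rt; aq. HCl work-up
Reagents that add atoms: none
Why: Masamune–Brooks homologation, in which the acyl imidazolide C-acylates the magnesium enolate of the malonate half ester and the adduct decarboxylates on acidification to the β-keto ester.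

Step 5
Reactants: 12 6-tert-butyl 1-methyl 3-oxohexanedioate
Product: 13 6-tert-butyl 1-methyl 3-(trimethylsilyloxy)hex-2-enedioate (E/Z mixture)
Conditions: Me3SiCl, Et3N, toluene, rt
Reagents that add atoms: chlorotrimethylsilane, C[Si](C)(C)Cl
Why: Silyl enol ether formation by O-silylation of the enolised β-keto ester under amine base, the first half of the usual two-stage preparation of 1-alkoxy-1,3-bis(silyloxy)dienes.

Step 6
Reactants: 13 6-tert-butyl 1-methyl 3-(trimethylsilyloxy)hex-2-enedioate
Product: 15 tert-butyl (3Z)-6-methoxy-4,6-bis(trimethylsilyloxy)hexa-3,5-dienoate, via lithium dienolate 14 (not isolated)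
Conditions: LiN(iPr)2 (0.98 equiv), THF, −78 → −40 °C; then Me3SiCl, −78 °C → rt; filtered under argon and used crude
Reagents that add atoms: chlorotrimethylsilane, C[Si](C)(C)Cl
Why: Vinylogous enolate formation and O-silylation: the amide base removes the γ-proton (C4) of the β-silyloxy enoate to give the cross-conjugated dienolate, which is more stable than the simple tert-butyl ester enolate, and the slight deficit of base lets any ester enolate equilibrate to it before silylation.

Step 7
Reactants: 7 (2R)-2-[4-(benzyloxy)phenyl]-5-(phenylsulfinyl)-2,3-dihydro-4H-pyran-4-one; 15 tert-butyl (3Z)-6-methoxy-4,6-bis(trimethylsilyloxy)hexa-3,5-dienoate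
Product: 18 tert-butyl 2-[(2R)-2-[4-(benzyloxy)phenyl]-5,7-dihydroxy-4-oxochroman-8-yl]acetate, via cycloadduct 16 (not isolated), via bis(trimethylsilyl) ether 17 (not isolated)
Conditions: 15 (2.5 equiv), toluene, rt, then 80 °C; then 10% aq. citric acid, THF, rt
Reagents that add atoms: none
Why: The electron-rich 1,1,3-trioxygenated diene adds to the sulfinyl-activated C5=C6 bond of 7 in a normal-demand Diels–Alder reaction (or its stepwise Mukaiyama–Michael/Claisen-type equivalent), the arm-bearing nucleophilic terminus bonding to the β-carbon C6 (future C8a'') and the ketene acetal carbon to C5 (future C4a''). Ring D is thus closed by an intermolecular (4+2) cycloaddition onto ring F; the cis-fused adduct holds sulfur and H8a'' syn, so benzenesulfenic acid leaves by thermal syn-elimination, and 1,4-loss of methanol (OMe from C5'', H from C8'') aromatises the ring to the bis(silyl) ether, which mild acid unmasks. The closest known reactions are Diels–Alder/aromatisation sequences of 1,3-bis(silyloxy)dienes with 3-sulfinylchromones, sulfinylquinones and haloquinones that give resorcinol and phloroglucinol rings. No new stereocentre survives, so facial selectivity is irrelevant, and C2'' is safe because ring F is not a flavanone until ring D is aromatic and the medium is never basic. The selectivity that counts is regiochemical: the largest HOMO coefficient of the diene lies on the arm-bearing terminus and the enone is polarised by the carbonyl and sulfinyl groups on C5, which places the acetate arm at C8'' beside O1'' and leaves C6'' unsubstituted. Excess diene also scavenges the sulfenic acid.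

Step 8
Reactants: 18 tert-butyl 2-[(2R)-2-[4-(benzyloxy)phenyl]-5,7-dihydroxy-4-oxochroman-8-yl]acetate
Product: 19 tert-butyl 2-[(2R)-7-(benzyloxy)-2-[4-(benzyloxy)phenyl]-5-hydroxy-4-oxochroman-8-yl]acetate
Conditions: BnOH, PPh3, diisopropyl azodicarboxylate, THF, 0 °C → rt
Reagents that add atoms: benzyl alcohol, OCc1ccccc1
Why: Mitsunobu etherification engages only the acidic, non-chelated 7''-phenol and leaves the hydrogen-bonded 5''-OH free, its neutral conditions avoid the base-induced ring opening that would racemise C2'', and the ether blocks lactonisation of the arm onto O7''.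

Step 9
Reactants: 19 tert-butyl 2-[(2R)-7-(benzyloxy)-2-[4-(benzyloxy)phenyl]-5-hydroxy-4-oxochroman-8-yl]acetate
Product: 20 2-[(2R)-7-(benzyloxy)-2-[4-(benzyloxy)phenyl]-5-hydroxy-4-oxochroman-8-yl]acetic acid
Conditions: CF3CO2H, anisole, CH2Cl2, 0 °C → rt
Reagents that add atoms: none
Why: Acidolysis of the tert-butyl ester (E1 loss of isobutene, anisole as cation trap), which aryl benzyl ethers and the flavanone should survive on brief exposure.

Step 10
Reactants: 20 2-[(2R)-7-(benzyloxy)-2-[4-(benzyloxy)phenyl]-5-hydroxy-4-oxochroman-8-yl]acetic acid; 21 1,3,5-tris(benzyloxy)benzene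
Product: 23 (2R)-7-(benzyloxy)-2-[4-(benzyloxy)phenyl]-5-hydroxy-8-{2-oxo-2-[2,4,6-tris(benzyloxy)phenyl]ethyl}chroman-4-one, via mixed trifluoroacetic anhydride 22 (not isolated)
Conditions: (CF3CO)2O, CH2Cl2, 0 °C → rt; aq. NaHCO3 work-up
Reagents that add atoms: none
Why: Friedel–Crafts acylation of a highly activated arene by the mixed trifluoroacetic anhydride of an arylacetic acid (the usual deoxybenzoin synthesis); the three equivalent positions of 21 give one ketone, and ring D, deactivated by its own C4'' carbonyl, should not compete.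

Step 11
Reactants: 23 (2R)-7-(benzyloxy)-2-[4-(benzyloxy)phenyl]-5-hydroxy-8-{2-oxo-2-[2,4,6-tris(benzyloxy)phenyl]ethyl}chroman-4-one; 24 3,4-bis(benzyloxy)benzaldehyde
Product: 25 (2R)-7-(benzyloxy)-2-[4-(benzyloxy)phenyl]-8-{(1E)-1-[3,4-bis(benzyloxy)phenyl]-3-oxo-3-[2,4,6-tris(benzyloxy)phenyl]prop-1-en-2-yl}-5-hydroxychroman-4-one
Conditions: piperidine (20 mol%), AcOH (20 mol%), 4 Å molecular sieves, toluene, 80 °C
Reagents that add atoms: none
Why: Knoevenagel-type aldol condensation at the benzylic α-methylene of the deoxybenzoin, which is far more acidic than C3''–H2 of ring F; with no free ortho-hydroxyl on ring A the enone cannot cyclise, and the buffered amine should leave the chelated ring F ketone unenolised so that C2'' is kept.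

Step 12
Reactants: 25 the α-aryl chalcone from step 11
Product: 26 (2R)-7-(benzyloxy)-2-[4-(benzyloxy)phenyl]-8-{(1E)-1-[3,4-bis(benzyloxy)phenyl]-3-[2-hydroxy-4,6-bis(benzyloxy)phenyl]-3-oxoprop-1-en-2-yl}-5-hydroxychroman-4-one
Conditions: BCl3 (2.5 equiv), CH2Cl2, −78 °C; then MeOH, aq. NaHCO3; used at once
Reagents that add atoms: none
Why: Chelation-directed ortho-debenzylation: boron bound to the ring A carbonyl cleaves one of the two equivalent ortho benzyl ethers at low temperature, the resulting boron chelate protects the second, and the non-chelating benzyl ethers are left in place.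

Step 13
Reactants: 26 the 2'-hydroxy-α-aryl chalcone from step 12
Product: 27 (2R,3S)-5,7-bis(benzyloxy)-3-[(2R)-7-(benzyloxy)-2-[4-(benzyloxy)phenyl]-5-hydroxy-4-oxochroman-8-yl]-2-[3,4-bis(benzyloxy)phenyl]chroman-4-one
Conditions: thiourea from 9-amino-9-deoxy-epi-quinidine or -epi-quinine and 3,5-bis(trifluoromethyl)phenyl isothiocyanate (10 mol%, pseudoenantiomer chosen for the (2R,3S) product), toluene, −20 °C → rt
Reagents that add atoms: none
Why: Intramolecular oxa-Michael addition (6-endo-trig) under bifunctional hydrogen-bond/Brønsted-base catalysis: the thiourea binds the enone carbonyl while the quinuclidine nitrogen delivers the ring A phenol to one face of C2 to set (2R), and C3 is protonated and equilibrated by the same base to the trans (3S) isomer.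

Step 14
Reactants: 27 the hexabenzyl biflavanone from step 13
Product: 28 (2R,3S)-2-(3,4-dihydroxyphenyl)-3-[(2R)-5,7-dihydroxy-2-(4-hydroxyphenyl)-4-oxochroman-8-yl]-5,7-dihydroxychroman-4-one (CNP0105436.3)
Conditions: H2 (1 atm), 10% Pd/C, EtOAc/MeOH, rt
Reagents that add atoms: none
Why: Catalytic hydrogenolysis removes all six aryl benzyl ethers under neutral conditions, which should spare the two flavanone carbonyls and the base-sensitive C2, C3 and C2'' centres.

**Compound list**

1 | 4-(benzyloxy)benzaldehyde | O=Cc1ccc(OCc2ccccc2)cc1 | starting material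
2 | (E)-1-methoxy-3-(trimethylsilyloxy)buta-1,3-diene | CO/C=C/C(=C)O[Si](C)(C)C | starting material
3 | (5R,1E)-5-[4-(benzyloxy)phenyl]-1-methoxy-5-(trimethylsilyloxy)pent-1-en-3-one | CO/C=C/C(=O)C[C@@H](O[Si](C)(C)C)c1ccc(OCc2ccccc2)cc1 | intermediate
4 | (2R)-2-[4-(benzyloxy)phenyl]-2,3-dihydro-4H-pyran-4-one | O=C1C[C@H](c2ccc(OCc3ccccc3)cc2)OC=C1 | intermediate
5 | (2R)-2-[4-(benzyloxy)phenyl]-6-chloro-5-(phenylsulfanyl)tetrahydro-4H-pyran-4-one (C5/C6 diastereomers) | O=C1C[C@H](c2ccc(OCc3ccccc3)cc2)OC(Cl)C1Sc1ccccc1 | intermediate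
6 | (2R)-2-[4-(benzyloxy)phenyl]-5-(phenylsulfanyl)-2,3-dihydro-4H-pyran-4-one | O=C1C[C@H](c2ccc(OCc3ccccc3)cc2)OC=C1Sc1ccccc1 | intermediate
7 | (2R)-2-[4-(benzyloxy)phenyl]-5-(phenylsulfinyl)-2,3-dihydro-4H-pyran-4-one (both sulfur epimers) | O=C1C[C@H](c2ccc(OCc3ccccc3)cc2)OC=C1S(=O)c1ccccc1 | intermediate
8 | 4-tert-butoxy-4-oxobutanoic acid | CC(C)(C)OC(=O)CCC(=O)O | starting material
9 | potassium 3-methoxy-3-oxopropanoate | COC(=O)CC(=O)[O-].[K+] | starting material
10 | tert-butyl 4-(1H-imidazol-1-yl)-4-oxobutanoate | CC(C)(C)OC(=O)CCC(=O)n1ccnc1 | intermediate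
11 | 6-tert-butoxy-2-(methoxycarbonyl)-3,6-dioxohexanoic acid (magnesium chelate in the flask) | COC(=O)C(C(=O)O)C(=O)CCC(=O)OC(C)(C)C | intermediate
12 | 6-tert-butyl 1-methyl 3-oxohexanedioate | COC(=O)CC(=O)CCC(=O)OC(C)(C)C | intermediate
13 | 6-tert-butyl 1-methyl 3-(trimethylsilyloxy)hex-2-enedioate (E/Z mixture) | COC(=O)C=C(CCC(=O)OC(C)(C)C)O[Si](C)(C)C | intermediate
14 | lithium 6-tert-butoxy-1-methoxy-6-oxo-3-(trimethylsilyloxy)hexa-1,3-dien-1-olate | [Li+].COC([O-])=CC(O[Si](C)(C)C)=CCC(=O)OC(C)(C)C | intermediate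
15 | tert-butyl (3Z)-6-methoxy-4,6-bis(trimethylsilyloxy)hexa-3,5-dienoate | CC(C)(C)OC(=O)C/C=C(\O[Si](C)(C)C)C=C(OC)O[Si](C)(C)C | intermediate
16 | tert-butyl 2-[(2R)-2-[4-(benzyloxy)phenyl]-5-methoxy-4-oxo-4a-(phenylsulfinyl)-5,7-bis(trimethylsilyloxy)-3,4,4a,5,8,8a-hexahydro-2H-chromen-8-yl]acetate (new centres undefined) | O=C1C[C@H](c2ccc(OCc3ccccc3)cc2)OC2C(CC(=O)OC(C)(C)C)C(O[Si](C)(C)C)=CC(OC)(O[Si](C)(C)C)C12S(=O)c1ccccc1 | intermediate
17 | tert-butyl 2-[(2R)-2-[4-(benzyloxy)phenyl]-4-oxo-5,7-bis(trimethylsilyloxy)chroman-8-yl]acetate | O=C1C[C@H](c2ccc(OCc3ccccc3)cc2)Oc2c1c(O[Si](C)(C)C)cc(O[Si](C)(C)C)c2CC(=O)OC(C)(C)C | intermediate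
18 | tert-butyl 2-[(2R)-2-[4-(benzyloxy)phenyl]-5,7-dihydroxy-4-oxochroman-8-yl]acetate | O=C1C[C@H](c2ccc(OCc3ccccc3)cc2)Oc2c1c(O)cc(O)c2CC(=O)OC(C)(C)C | intermediate
19 | tert-butyl 2-[(2R)-7-(benzyloxy)-2-[4-(benzyloxy)phenyl]-5-hydroxy-4-oxochroman-8-yl]acetate | O=C1C[C@H](c2ccc(OCc3ccccc3)cc2)Oc2c1c(O)cc(OCc1ccccc1)c2CC(=O)OC(C)(C)C | intermediate
20 | 2-[(2R)-7-(benzyloxy)-2-[4-(benzyloxy)phenyl]-5-hydroxy-4-oxochroman-8-yl]acetic acid | O=C1C[C@H](c2ccc(OCc3ccccc3)cc2)Oc2c1c(O)cc(OCc1ccccc1)c2CC(=O)O | intermediate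
21 | 1,3,5-tris(benzyloxy)benzene | c1ccc(COc2cc(OCc3ccccc3)cc(OCc3ccccc3)c2)cc1 | starting material
22 | mixed anhydride of 20 with trifluoroacetic acid | O=C1C[C@H](c2ccc(OCc3ccccc3)cc2)Oc2c1c(O)cc(OCc1ccccc1)c2CC(=O)OC(=O)C(F)(F)F | intermediate
23 | (2R)-7-(benzyloxy)-2-[4-(benzyloxy)phenyl]-5-hydroxy-8-{2-oxo-2-[2,4,6-tris(benzyloxy)phenyl]ethyl}chroman-4-one | O=C1C[C@H](c2ccc(OCc3ccccc3)cc2)Oc2c1c(O)cc(OCc1ccccc1)c2CC(=O)c1c(OCc2ccccc2)cc(OCc2ccccc2)cc1OCc1ccccc1 | intermediate
24 | 3,4-bis(benzyloxy)benzaldehyde | O=Cc1ccc(OCc2ccccc2)c(OCc2ccccc2)c1 | starting material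
25 | (2R)-7-(benzyloxy)-2-[4-(benzyloxy)phenyl]-8-{(1E)-1-[3,4-bis(benzyloxy)phenyl]-3-oxo-3-[2,4,6-tris(benzyloxy)phenyl]prop-1-en-2-yl}-5-hydroxychroman-4-one | O=C1C[C@H](c2ccc(OCc3ccccc3)cc2)Oc2c1c(O)cc(OCc1ccccc1)c2/C(=C\c1ccc(OCc2ccccc2)c(OCc2ccccc2)c1)C(=O)c1c(OCc2ccccc2)cc(OCc2ccccc2)cc1OCc1ccccc1 | intermediate
26 | (2R)-7-(benzyloxy)-2-[4-(benzyloxy)phenyl]-8-{(1E)-1-[3,4-bis(benzyloxy)phenyl]-3-[2-hydroxy-4,6-bis(benzyloxy)phenyl]-3-oxoprop-1-en-2-yl}-5-hydroxychroman-4-one | O=C1C[C@H](c2ccc(OCc3ccccc3)cc2)Oc2c1c(O)cc(OCc1ccccc1)c2/C(=C\c1ccc(OCc2ccccc2)c(OCc2ccccc2)c1)C(=O)c1c(O)cc(OCc2ccccc2)cc1OCc1ccccc1 | intermediate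
27 | (2R,3S)-5,7-bis(benzyloxy)-3-[(2R)-7-(benzyloxy)-2-[4-(benzyloxy)phenyl]-5-hydroxy-4-oxochroman-8-yl]-2-[3,4-bis(benzyloxy)phenyl]chroman-4-one | O=C1C[C@H](c2ccc(OCc3ccccc3)cc2)Oc2c1c(O)cc(OCc1ccccc1)c2[C@@H]1C(=O)c2c(OCc3ccccc3)cc(OCc3ccccc3)cc2O[C@H]1c1ccc(OCc2ccccc2)c(OCc2ccccc2)c1 | intermediate
28 | (2R,3S)-2-(3,4-dihydroxyphenyl)-3-[(2R)-5,7-dihydroxy-2-(4-hydroxyphenyl)-4-oxochroman-8-yl]-5,7-dihydroxychroman-4-one | O=C1C[C@H](c2ccc(O)cc2)Oc2c1c(O)cc(O)c2[C@@H]1C(=O)c2c(O)cc(O)cc2O[C@H]1c1ccc(O)c(O)c1 | target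

**Count and risks**

Total steps: 14. Longest linear sequence: 11 steps (steps 1–3 and 7–14 from 1; the diene branch, steps 4–6 and 7–14, is equally long).

Steps most likely to fail:

1. Step 7. The cycloaddition may be slow because the diene terminus is substituted and the dienophile β-carbon carries a donor oxygen; the diene may be desilylated by the sulfenic acid, or the reaction may stop after the first C–C bond. The fallback makes the same two bonds in two ionic stages. It sets out from 7 and 15: Me3SiOTf-catalysed Mukaiyama–Michael addition in CH2Cl2 at −78 °C and aqueous work-up should give the Michael adduct 6-tert-butyl 1-methyl 4-[(6R)-6-[4-(benzyloxy)phenyl]-4-oxo-3-(phenylsulfinyl)tetrahydro-2H-pyran-2-yl]-3-oxohexanedioate F1. DBU in toluene should then close C4a''–C5'' by Dieckmann condensation of the α-sulfinyl ketone onto the methyl ester, and warming to 80 °C should expel benzenesulfenic acid and let the ring tautomerise to the phenol. The fallback returns to the route at 18.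

2. Step 13. Facial selectivity at C2 may be poor on this hindered α-aryl enone, an uncatalysed background closure may compete, and reversible ring opening may erode the result. The fallback gives up catalyst control. It sets out from 26: closure with catalytic Et3N in CH2Cl2/MeOH at rt should give, under thermodynamic 2,3-trans control, 27 together with its (2S,3R,2''R) diastereomer F2. The two are diastereomers and would be separated by chromatography, and the unwanted one would be re-equilibrated with the same base and recycled. The fallback returns at 27.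

3. Step 11. Condensation at the methylene flanked by two di-ortho-substituted aryl groups may be sluggish, and prolonged heating with amine may begin to epimerise C2''. The fallback lets ring closure drive the condensation. It sets out from 23: BCl3 in CH2Cl2 at −78 °C should give the 2-hydroxy ketone (2R)-7-(benzyloxy)-2-[4-(benzyloxy)phenyl]-5-hydroxy-8-{2-[2-hydroxy-4,6-bis(benzyloxy)phenyl]-2-oxoethyl}chroman-4-one F3. Pyrrolidine-mediated condensation with 24 in EtOH at 50 °C should then pass through 26 in the flask and close directly to the trans chromanones, 27 and the diastereomer described under step 13, which are separated as there. The fallback returns at 27.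

**Further compounds**

F1 | step 7 | 6-tert-butyl 1-methyl 4-[(6R)-6-[4-(benzyloxy)phenyl]-4-oxo-3-(phenylsulfinyl)tetrahydro-2H-pyran-2-yl]-3-oxohexanedioate | COC(=O)CC(=O)C(CC(=O)OC(C)(C)C)C1O[C@@H](c2ccc(OCc3ccccc3)cc2)CC(=O)C1S(=O)c1ccccc1
F2 | step 13 | (2S,3R)-5,7-bis(benzyloxy)-3-[(2R)-7-(benzyloxy)-2-[4-(benzyloxy)phenyl]-5-hydroxy-4-oxochroman-8-yl]-2-[3,4-bis(benzyloxy)phenyl]chroman-4-one | O=C1C[C@H](c2ccc(OCc3ccccc3)cc2)Oc2c1c(O)cc(OCc1ccccc1)c2[C@H]1C(=O)c2c(OCc3ccccc3)cc(OCc3ccccc3)cc2O[C@@H]1c1ccc(OCc2ccccc2)c(OCc2ccccc2)c1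
F3 | step 11 | (2R)-7-(benzyloxy)-2-[4-(benzyloxy)phenyl]-5-hydroxy-8-{2-[2-hydroxy-4,6-bis(benzyloxy)phenyl]-2-oxoethyl}chroman-4-one | O=C1C[C@H](c2ccc(OCc3ccccc3)cc2)Oc2c1c(O)cc(OCc1ccccc1)c2CC(=O)c1c(O)cc(OCc2ccccc2)cc1OCc1ccccc1
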